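**Remarks on the chemistry.** The target is achiral. The single stereocentre carried from 7 to 13 (the methyl-bearing sp3 carbon) is racemic and is destroyed in step 8, so no configuration has to be controlled. Compounds 1, 5 and 9 are taken to be commercial. Naphthalene numbering used throughout: C1 bears the trimethoxyphenyl ring C, C2 and C3 the methyl groups, C6 the hydroxyl, C7 the methoxy group; ring A is C1–C4/C4a/C8a, ring B is C4a/C5–C8/C8a.

## Analysis of the target

The target 15 is a 1-arylnaphthalene. Ring A carries the 3,4,5-trimethoxyphenyl ring C at C1, methyl groups at C2 and C3 and a hydrogen at C4; ring B carries the free hydroxyl at C6 and a methoxy group at C7. There is no stereocentre, and the C1–aryl axis is not stereogenic because ring C is symmetric about it, so any sp3 centre made on the way only has to disappear again. The sensitive features are the electron-rich naphthol, which is prone to oxidation and is best released last, and the one phenolic oxygen among four methyl ethers, which cannot be singled out by demethylation at the end and must be differentiated from the first compound. The difficulty is regiochemical and steric: ring C has to sit on the ring-A carbon attached to C8a, which lies para to the C6 oxygen, and C1, C2 and C3 are three contiguous fully substituted carbons with a crowded C1=C2 bond. The strategy rests on that bond. C1 carries two aryl groups (ring C and C8a of ring B) and C2 carries a methyl group and C3, so C1 maps onto a diaryl ketone carbon and C2 onto a methyl ketone carbon. Joining these two electrophilic carbons reductively closes ring A at the dihydronaphthalene level, and C3 and C4 are aromatized afterwards.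

## Retrosynthetic reasoning

**15 ⇒ 14.** The C6 oxygen is traced back to a benzyl ether. Benzyl is chosen because it is stable to base, organolithium reagents, aqueous acid and low-valent titanium, and because neutral hydrogenolysis removes it without touching the four methyl ethers. The forward step only has to cleave one O–CH2Ph bond on a finished naphthalene.

**14 ⇒ 13.** The C3–C4 bond of ring A is returned to the sp3 level, giving the dihydronaphthalene 13 with the C1=C2 bond in place. Ring A then needs to be closed only as a cyclohexene, and the C3 centre never needs control. The forward step is a dehydrogenation that removes the hydrogens at C3 and C4.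

**13 ⇒ 12.** The C1=C2 bond is cut into two carbonyl groups, giving the 1,6-diketone 12. This is the only ring-A bond whose two ends are fully substituted sp2 carbons, so it is the only one that translates into two ketones without extra functional groups. Cutting C1–C8a would instead hand the regiochemistry to the directing effects of ring B, and cutting C2–C3 or C3–C4 would leave the crowded alkene still to be made. The forward reaction must join two electrophilic carbons reductively and intramolecularly, and remove both oxygens.

**12 ⇒ 8 + 9.** The C1–C8a bond is cut between an aryl anion at C8a and an acyl cation equivalent at C1. The anion comes from the aryl bromide 8 by lithium–bromine exchange, so the bromine fixes the regiochemistry on ring B. The acyl equivalent is the nitrile 9, which delivers the ketone oxidation level directly. The methyl ketone has to be masked during the organolithium step, hence the dioxolane in 8; one acidic work-up hydrolyses the ketimine and the ketal together.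

**8 ⇒ 7.** The dioxolane is traced back to the methyl ketone 7, an ordinary ketalization.

**7 ⇒ 4 + 5.** The C3–C4 bond is cut between a benzylic electrophile (4) and a nucleophilic C3. The nucleophile is the enolate of the symmetric diketone 5, which already carries C3 with its methyl group and C2 with its methyl group. The second acetyl group is a disposable activator, removed by retro-Claisen cleavage. Because 5 is symmetric, cleavage of either acetyl group gives the same ketone.

**4 ⇒ 3 ⇒ 2 ⇒ 1.** The benzylic bromide goes back through the alcohol 3 and the aldehyde 2 to the bromophenol 1. Compound 1 holds all of ring B with the correct pattern: the bromine sits on the future C8a (para to the hydroxyl), the aldehyde carbon is the future C4, the hydroxyl is the C6 oxygen and the methoxy group is at C7.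

## Alternatives that were turned down

**Alternative 1:** Tethered styrene–alkyne cycloaddition. C1–C8a and C2–C3 are cut together, with C2 and C3 carried as the carbonyl and CH2–O carbons of a lactone. The precursor is the cinnamyl arylpropiolate A1, (E)-3-(3-benzyloxy-4-methoxyphenyl)prop-2-en-1-yl 3-(3,4,5-trimethoxyphenyl)prop-2-ynoate.
- Forward key step: on heating in nitrobenzene the styrene of A1 (C8a, C4a, C4, C3) serves as diene and the alkyne (C2, C1) as dienophile in an intramolecular dehydro-Diels–Alder reaction. Ring B rearomatizes and the solvent dehydrogenates the adduct to the arylnaphthalene lactone A2, 6-benzyloxy-7-methoxy-9-(3,4,5-trimethoxyphenyl)naphtho[2,3-c]furan-1(3H)-one.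
- For it: two C–C bonds, ring A and full aromaticity arrive in one operation from two simple halves. On convergence and bond count in the key step it is stronger than the chosen route.
- Against it: nothing fixes which ortho carbon of ring B takes part, so closure next to the benzyloxy group competes with closure para to it. The electron-rich arylalkyne can also act as the diene toward the cinnamyl alkene, which fuses ring C instead of ring B. Above all, C2 and C3 emerge as a lactone, so the lactone must be reduced and two benzylic C–O bonds removed to reach two methyl groups, at least two further reductive operations on a naphthalene that must not be over-reduced.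
- Comparison: the chosen route carries both methyl groups at their final oxidation level from compound 5 and fixes the ring-B regiochemistry with the bromine of 1.

**Alternative 2:** Parham cyclization onto a γ-lactone. C4–C4a is cut, with C4 as a lactone carbonyl and C1 as a carbinol carbon that already bears both aryl rings. The precursor is the bromo lactone A3, 5-(4-benzyloxy-2-bromo-5-methoxyphenyl)-3,4-dimethyl-5-(3,4,5-trimethoxyphenyl)oxolan-2-one.
- Forward key step: tert-butyllithium exchanges the bromine of A3; the aryllithium attacks the lactone carbonyl, and the bridged hemiketal alkoxide opens to the hydroxy tetralone A4, 7-benzyloxy-4-hydroxy-6-methoxy-2,3-dimethyl-4-(3,4,5-trimethoxyphenyl)-3,4-dihydronaphthalen-1(2H)-one.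
- For it: an anionic ring closure is fast and needs neither high dilution nor a heterogeneous metal. The bromine fixes the regiochemistry, and aromatization later needs only reduction and dehydration, no oxidant. As a ring closure it is more predictable than a McMurry coupling.
- Against it: A3 is hard to make. Its carbinol carbon carries two aryl groups, the ring oxygen and a secondary carbon next to another methyl-bearing carbon, so a branched nucleophile must be added to a hindered, ortho-brominated diaryl ketone. In the key step the lactone α-hydrogen can quench the aryllithium by proton transfer. A4 then needs ketone reduction, double dehydration and debenzylation, three steps against two after the chosen key step.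
- Comparison: the chosen route concedes the cleaner ring closure but reaches its precursor 12 by an enolate alkylation and an aryllithium addition to a nitrile, and the key step gives the alkene oxidation level directly.

**Alternative 3:** Prins–Friedel–Crafts annulation. C1–C2 and C1–C8a are both cut at one aldehyde carbon. The partners are the alkenyl arene A5, 2-benzyloxy-1-methoxy-4-(2-methylbut-2-en-1-yl)benzene, and the aldehyde A6, 3,4,5-trimethoxybenzaldehyde.
- Forward key step: BF3·OEt2 activates A6; the CH terminus of the trisubstituted alkene of A5 attacks it (C1–C2), the tertiary cation loses a benzylic proton, and the resulting benzylic alcohol ionizes and alkylates ring B para to the benzyloxy group (C1–C8a). The product is the dihydronaphthalene A7, 7-benzyloxy-6-methoxy-2,3-dimethyl-1-(3,4,5-trimethoxyphenyl)-1,2-dihydronaphthalene.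
- For it: it is the shortest and most convergent plan, a two-component annulation that forms two bonds and uses a commercial aldehyde as C1. On step count it beats the chosen route.
- Against it: every selectivity depends on relative rates in a cationic manifold with three electron-rich arenes. The activated aldehyde can hydroxyalkylate ring B directly and go on to triarylmethanes. Acid can move the alkene of A5 into conjugation with ring B, which changes the nucleophilic carbon and the connectivity. BF3 also threatens the benzyl ether, and the reaction is intermolecular.
- Comparison: in the chosen route each new bond is dictated by a functional group (a C–Br bond, a nitrile, two ketones), not by relative nucleophilicity; the price is a longer linear sequence.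

Key step: step 7

## Route

**Step 1**
Reactants: 1 6-bromoisovanillin (2-bromo-5-hydroxy-4-methoxybenzaldehyde)
Product: 2 5-benzyloxy-2-bromo-4-methoxybenzaldehyde
Conditions: BnBr, K2CO3, DMF, 60 °C
Reagents that add atoms: benzyl bromide, BrCc1ccccc1
Why: Williamson ether synthesis on the phenoxide; the aldehyde and the aryl bromide are inert, and the benzyl group marks the future C6 oxygen against the methyl ethers.

**Step 2**
Reactants: 2 5-benzyloxy-2-bromo-4-methoxybenzaldehyde
Product: 3 (5-benzyloxy-2-bromo-4-methoxyphenyl)methanol
Conditions: NaBH4, MeOH–THF, 0 °C
Reagents that add atoms: none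
Why: Borohydride reduction of an aromatic aldehyde; the aryl bromide and the ethers are untouched.

**Step 3**
Reactants: 3 (5-benzyloxy-2-bromo-4-methoxyphenyl)methanol
Product: 4 1-benzyloxy-4-bromo-5-(bromomethyl)-2-methoxybenzene
Conditions: PBr3, CH2Cl2, 0 °C
Reagents that add atoms: phosphorus tribromide (PBr3), BrP(Br)Br
Why: Conversion of a benzylic alcohol into the bromide via its phosphite ester; the para-methoxy group makes the substitution fast at 0 °C, and the reactive bromide should be used without long storage.

**Step 4**
Reactants: 4 1-benzyloxy-4-bromo-5-(bromomethyl)-2-methoxybenzene; 5 3-methylpentane-2,4-dione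
Product: 7 rac-4-(5-benzyloxy-2-bromo-4-methoxyphenyl)-3-methylbutan-2-one, via alkylated diketone 6 (not isolated)
Conditions: NaH, THF, 0 °C to rt; then 2 M aq NaOH, EtOH, 40 °C
Reagents that add atoms: none
Why: C-alkylation of the stabilized sodium enolate of 5 by the benzylic bromide (SN2) makes the C3–C4 bond, then hydroxide cleaves the non-enolizable 2,2-disubstituted 1,3-diketone 6 by retro-Claisen deacetylation. Because 6 is symmetric, loss of either acetyl group gives 7.

**Step 5**
Reactants: 7 rac-4-(5-benzyloxy-2-bromo-4-methoxyphenyl)-3-methylbutan-2-one
Product: 8 rac-2-[1-(5-benzyloxy-2-bromo-4-methoxyphenyl)propan-2-yl]-2-methyl-1,3-dioxolane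
Conditions: HOCH2CH2OH, p-TsOH·H2O (cat.), toluene, reflux, Dean–Stark
Reagents that add atoms: ethylene glycol, OCCO
Why: Acid-catalysed ketalization driven by azeotropic removal of water; it masks the ketone and its α-hydrogens against the aryllithium of step 6.

**Step 6**
Reactants: 8 rac-2-[1-(5-benzyloxy-2-bromo-4-methoxyphenyl)propan-2-yl]-2-methyl-1,3-dioxolane; 9 3,4,5-trimethoxybenzonitrile
Product: 12 rac-4-[5-benzyloxy-4-methoxy-2-(3,4,5-trimethoxybenzoyl)phenyl]-3-methylbutan-2-one, via aryllithium 10 (not isolated), via lithium ketimide 11 (not isolated)
Conditions: n-BuLi, THF, −78 °C; then 9, −78 °C to rt; then 2 M aq HCl, THF, rt to 50 °C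
Reagents that add atoms: water, O
Why: Lithium–bromine exchange at −78 °C is faster than any deprotonation; addition of the aryllithium to the nitrile stops at the ketimide, so no over-addition can occur. Aqueous acid then hydrolyses the diaryl ketimine to the ketone and the dioxolane to the methyl ketone in the same work-up.

**Step 7**
Reactants: 12 rac-4-[5-benzyloxy-4-methoxy-2-(3,4,5-trimethoxybenzoyl)phenyl]-3-methylbutan-2-one
Product: 13 rac-7-benzyloxy-6-methoxy-2,3-dimethyl-4-(3,4,5-trimethoxyphenyl)-1,2-dihydronaphthalene
Conditions: TiCl3(DME)1.5, Zn–Cu, DME, reflux; 12 added slowly by syringe pump (high dilution)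
Reagents that add atoms: none
Why: Intramolecular McMurry coupling: low-valent titanium made from TiCl3(DME)1.5 and the Zn–Cu couple transfers single electrons to both carbonyl groups of 12, the diaryl ketone first because its ketyl is benzophenone-like and persistent. The two titanium-bound ketyls combine at C1 and C2 to a cyclic titanium pinacolate, and at reflux both C–O bonds are cleaved on the metal to release the C1=C2 alkene. The closest known reaction type is the intramolecular keto–keto McMurry cyclization that gives tetrasubstituted cycloalkenes. Ring A closes as a six-membered carbocycle by bond formation between the two carbonyl carbons, a 6-exo-trig closure seen from either ketyl carbon onto the other carbonyl, helped by the two tether atoms C8a and C4a being held ortho on ring B. No stereocentre is created; the existing methyl-bearing centre is untouched, stays racemic and is erased in step 8. The step needs ring closure to beat intermolecular coupling and to beat enolization or aldol reaction of the methyl ketone. Slow addition keeps the stationary concentration of 12 low, the diaryl ketone cannot enolize and is reduced ahead of the methyl ketone, and the product alkene is conjugated with two arenes, which eases the deoxygenation. Aryl benzyl and methyl ethers are inert to low-valent titanium, and any migration of the double bond within ring A is harmless because step 8 aromatizes every isomer.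

**Step 8**
Reactants: 13 rac-7-benzyloxy-6-methoxy-2,3-dimethyl-4-(3,4,5-trimethoxyphenyl)-1,2-dihydronaphthalene
Product: 14 6-benzyloxy-7-methoxy-2,3-dimethyl-1-(3,4,5-trimethoxyphenyl)naphthalene
Conditions: DDQ (1.1 equiv), toluene, 80 °C
Reagents that add atoms: none
Why: Quinone dehydrogenation: hydride abstraction from the benzylic C4 position (cation stabilized by the para methoxy group at C7) and loss of the C3 proton give the naphthalene. A simple benzyl ether is far slower to oxidize than the dihydroarene when the quinone is not used in excess.

**Step 9**
Reactants: 14 6-benzyloxy-7-methoxy-2,3-dimethyl-1-(3,4,5-trimethoxyphenyl)naphthalene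
Product: 15 3-methoxy-6,7-dimethyl-5-(3,4,5-trimethoxyphenyl)naphthalen-2-ol (the target; in the numbering used here 7-methoxy-2,3-dimethyl-1-(3,4,5-trimethoxyphenyl)naphthalen-6-ol)
Conditions: H2 (1 atm), Pd/C, EtOAc–EtOH, rt
Reagents that add atoms: none
Why: Hydrogenolysis of the aryl benzyl ether over Pd/C; the naphthalene core and the methyl ethers are not reduced under these mild conditions, and the oxidation-sensitive naphthol is released only at the end.

## Compound list

1 | 6-bromoisovanillin (2-bromo-5-hydroxy-4-methoxybenzaldehyde) | COc1cc(Br)c(C=O)cc1O | starting material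
2 | 5-benzyloxy-2-bromo-4-methoxybenzaldehyde | COc1cc(Br)c(C=O)cc1OCc1ccccc1 | intermediate
3 | (5-benzyloxy-2-bromo-4-methoxyphenyl)methanol | COc1cc(Br)c(CO)cc1OCc1ccccc1 | intermediate
4 | 1-benzyloxy-4-bromo-5-(bromomethyl)-2-methoxybenzene | COc1cc(Br)c(CBr)cc1OCc1ccccc1 | intermediate
5 | 3-methylpentane-2,4-dione | CC(=O)C(C)C(C)=O | starting material
6 | 3-[(5-benzyloxy-2-bromo-4-methoxyphenyl)methyl]-3-methylpentane-2,4-dione | CC(=O)C(C)(Cc1cc(OCc2ccccc2)c(OC)cc1Br)C(C)=O | intermediate (not isolated)
7 | rac-4-(5-benzyloxy-2-bromo-4-methoxyphenyl)-3-methylbutan-2-one | CC(=O)C(C)Cc1cc(OCc2ccccc2)c(OC)cc1Br | intermediate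
8 | rac-2-[1-(5-benzyloxy-2-bromo-4-methoxyphenyl)propan-2-yl]-2-methyl-1,3-dioxolane | CC1(OCCO1)C(C)Cc1cc(OCc2ccccc2)c(OC)cc1Br | intermediate
9 | 3,4,5-trimethoxybenzonitrile | COc1cc(C#N)cc(OC)c1OC | starting material
10 | rac-{4-benzyloxy-5-methoxy-2-[2-(2-methyl-1,3-dioxolan-2-yl)propyl]phenyl}lithium | [Li]c1cc(OC)c(OCc2ccccc2)cc1CC(C)C1(C)OCCO1 | intermediate (not isolated)
11 | rac-N-lithio-1-{4-benzyloxy-5-methoxy-2-[2-(2-methyl-1,3-dioxolan-2-yl)propyl]phenyl}-1-(3,4,5-trimethoxyphenyl)methanimine | [Li]N=C(c1cc(OC)c(OC)c(OC)c1)c1cc(OC)c(OCc2ccccc2)cc1CC(C)C1(C)OCCO1 | intermediate (not isolated)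
12 | rac-4-[5-benzyloxy-4-methoxy-2-(3,4,5-trimethoxybenzoyl)phenyl]-3-methylbutan-2-one | CC(=O)C(C)Cc1cc(OCc2ccccc2)c(OC)cc1C(=O)c1cc(OC)c(OC)c(OC)c1 | intermediate
13 | rac-7-benzyloxy-6-methoxy-2,3-dimethyl-4-(3,4,5-trimethoxyphenyl)-1,2-dihydronaphthalene | COc1cc2c(cc1OCc1ccccc1)CC(C)C(C)=C2c1cc(OC)c(OC)c(OC)c1 | intermediate
14 | 6-benzyloxy-7-methoxy-2,3-dimethyl-1-(3,4,5-trimethoxyphenyl)naphthalene | COc1cc2c(-c3cc(OC)c(OC)c(OC)c3)c(C)c(C)cc2cc1OCc1ccccc1 | intermediate
15 | 3-methoxy-6,7-dimethyl-5-(3,4,5-trimethoxyphenyl)naphthalen-2-ol | COc1cc2c(-c3cc(OC)c(OC)c(OC)c3)c(C)c(C)cc2cc1O | target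

## Step count and risk

Total step count: 9. Longest linear sequence: 9 steps (1 → 15); compounds 5 and 9 enter as purchased.

**Step 7 (key step).** The most likely failure is intermolecular ketyl coupling to dimers and oligomers when the stationary concentration of 12 rises. The titanium chlorides may also enolize the methyl ketone, which then adds in an aldol sense to the diaryl ketone, or the diaryl ketone may simply be reduced to the carbinol without coupling.
- Fallback, from 12 back to 13: the ring is closed by a samarium ketyl–carbonyl cyclization and the oxygens are removed in separate steps. SmI2 in THF with HMPA at low temperature should reduce the diaryl ketone to its ketyl, which adds to the methyl ketone to give 6-benzyloxy-7-methoxy-2,3-dimethyl-1-(3,4,5-trimethoxyphenyl)-1,2,3,4-tetrahydronaphthalene-1,2-diol F1. The cis-diol is expected from chelation of both oxygens on samarium.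
- Thiocarbonyldiimidazole in refluxing toluene would convert F1 into the cyclic thiocarbonate 7-benzyloxy-8-methoxy-3a,4-dimethyl-9b-(3,4,5-trimethoxyphenyl)-3a,4,5,9b-tetrahydronaphtho[1,2-d][1,3]dioxole-2-thione F2.
- Corey–Winter fragmentation of F2 with P(OMe)3 at reflux would then give the alkene 13.

**Step 6.** The aryllithium 10 may act as a base, removing a ring proton of 9 next to the cyano group, or may be quenched before it adds. The hindered N–H ketimine may also hydrolyse slowly and condense with the freed methyl ketone.
- Fallback, from 8 back to 12: the C1 carbon is introduced at the alcohol level. The aryllithium 10 made from 8 (n-BuLi, THF, −78 °C) is added to 3,4,5-trimethoxybenzaldehyde (the aldehyde labelled A6 above, used here as a reagent) to give {4-benzyloxy-5-methoxy-2-[2-(2-methyl-1,3-dioxolan-2-yl)propyl]phenyl}(3,4,5-trimethoxyphenyl)methanol F3.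
- MnO2 in CH2Cl2 oxidizes the doubly benzylic alcohol to {4-benzyloxy-5-methoxy-2-[2-(2-methyl-1,3-dioxolan-2-yl)propyl]phenyl}(3,4,5-trimethoxyphenyl)methanone F4.
- Aqueous HCl in THF removes the dioxolane to give 12.

**Step 4.** The ambident diketone enolate may be alkylated on oxygen, and the p-alkoxybenzyl-type bromide 4 may ionize and be solvolysed if the hydroxide stage is started before C-alkylation is complete.
- Fallback, from 4 back to 7: a β-keto ester is used as nucleophile and the activating group is removed by dealkoxycarbonylation. The sodium enolate of ethyl 2-methylacetoacetate (NaH, THF) is alkylated with 4 to give ethyl 2-[(5-benzyloxy-2-bromo-4-methoxyphenyl)methyl]-2-methyl-3-oxobutanoate F5.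
- Krapcho reaction of F5 (LiCl, wet DMSO, 150 °C) removes the ester group under neutral conditions, avoiding competing acyl cleavage, and gives 7.

**Step 8.** Oxidation may go beyond aromatization: hydride abstraction from the benzylic methyl groups of the electron-rich naphthalene or from the O-benzyl CH2 group (oxidative debenzylation) if the quinone is in excess or the reaction runs long.
- Fallback, from 13 back to 14: catalytic dehydrogenation over Pd/C in refluxing mesitylene, with no stoichiometric oxidant. Hydrogen released on the metal may already cleave part of the benzyl ether, which is harmless because step 9 does the same. No new compound is formed.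

## Further compounds

F1 | step 7 | 6-benzyloxy-7-methoxy-2,3-dimethyl-1-(3,4,5-trimethoxyphenyl)-1,2,3,4-tetrahydronaphthalene-1,2-diol (racemic, cis-diol expected, mixture at C3) | COc1cc2c(cc1OCc1ccccc1)CC(C)C(C)(O)C2(O)c1cc(OC)c(OC)c(OC)c1
F2 | step 7 | 7-benzyloxy-8-methoxy-3a,4-dimethyl-9b-(3,4,5-trimethoxyphenyl)-3a,4,5,9b-tetrahydronaphtho[1,2-d][1,3]dioxole-2-thione (cyclic thiocarbonate of F1, racemic, mixture at C4) | COc1cc2c(cc1OCc1ccccc1)CC(C)C1(C)OC(=S)OC12c1cc(OC)c(OC)c(OC)c1
F3 | step 6 | {4-benzyloxy-5-methoxy-2-[2-(2-methyl-1,3-dioxolan-2-yl)propyl]phenyl}(3,4,5-trimethoxyphenyl)methanol (diastereomer mixture) | CC1(OCCO1)C(C)Cc1cc(OCc2ccccc2)c(OC)cc1C(O)c1cc(OC)c(OC)c(OC)c1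
F4 | step 6 | rac-{4-benzyloxy-5-methoxy-2-[2-(2-methyl-1,3-dioxolan-2-yl)propyl]phenyl}(3,4,5-trimethoxyphenyl)methanone | CC1(OCCO1)C(C)Cc1cc(OCc2ccccc2)c(OC)cc1C(=O)c1cc(OC)c(OC)c(OC)c1
F5 | step 4 | rac-ethyl 2-[(5-benzyloxy-2-bromo-4-methoxyphenyl)methyl]-2-methyl-3-oxobutanoate | CCOC(=O)C(C)(Cc1cc(OCc2ccccc2)c(OC)cc1Br)C(C)=O
F0 | step 8 | none | none
A1 | alternative 1 | (E)-3-(3-benzyloxy-4-methoxyphenyl)prop-2-en-1-yl 3-(3,4,5-trimethoxyphenyl)prop-2-ynoate | COc1ccc(/C=C/COC(=O)C#Cc2cc(OC)c(OC)c(OC)c2)cc1OCc1ccccc1
A2 | alternative 1 | 6-benzyloxy-7-methoxy-9-(3,4,5-trimethoxyphenyl)naphtho[2,3-c]furan-1(3H)-one | COc1cc2c(-c3cc(OC)c(OC)c(OC)c3)c3C(=O)OCc3cc2cc1OCc1ccccc1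
A3 | alternative 2 | 5-(4-benzyloxy-2-bromo-5-methoxyphenyl)-3,4-dimethyl-5-(3,4,5-trimethoxyphenyl)oxolan-2-one (diastereomer mixture) | CC1C(C)C(OC1=O)(c1cc(OC)c(OC)c(OC)c1)c1cc(OC)c(OCc2ccccc2)cc1Br
A4 | alternative 2 | 7-benzyloxy-4-hydroxy-6-methoxy-2,3-dimethyl-4-(3,4,5-trimethoxyphenyl)-3,4-dihydronaphthalen-1(2H)-one (diastereomer mixture) | COc1cc2c(cc1OCc1ccccc1)C(=O)C(C)C(C)C2(O)c1cc(OC)c(OC)c(OC)c1
A5 | alternative 3 | 2-benzyloxy-1-methoxy-4-(2-methylbut-2-en-1-yl)benzene (E/Z mixture) | CC=C(C)Cc1ccc(OC)c(OCc2ccccc2)c1
A6 | alternative 3 | 3,4,5-trimethoxybenzaldehyde | COc1cc(C=O)cc(OC)c1OC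
A7 | alternative 3 | 7-benzyloxy-6-methoxy-2,3-dimethyl-1-(3,4,5-trimethoxyphenyl)-1,2-dihydronaphthalene (diastereomer mixture) | COc1cc2c(C=C(C)C(C)C2c2cc(OC)c(OC)c(OC)c2)cc1OCc1ccccc1
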